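The readings are calculated for substances that don't exist.

Time is the first thing to ask about in this flask: a reading at some minute is a stop on a road, and you want to know where the road ends.

| flask | substrate | partner | remark | time |
|---|---|---|---|---|
| beta | 0.050 M | 0.035 M | run made earlier |  |
| alpha | 0.034 M | 0.035 M | run made earlier |  |
| theta | 0.075 M | 0.035 M | run made earlier |  |
| north-west | 0.050 M | 0.0350 M | everything together in a closed stirred flask, run for 15 min | 15 min |
| east | 0.050 M | 0.0350 M (fed, over 12.0 min) | a stirred flask in which partner is dosed at a steady rate over 12.0 min without added volume, worked up at 15 min | 15 min |
| south-east | 0.050 M | 0.0350 M | a single well-mixed tank run continuously and read at steady state, 15 min in it on average |  |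
| south-west | 0.050 M (fed, over 12.0 min) | 0.0350 M | all but substrate at the start; substrate goes in evenly over 12.0 min, the run ends at 15 min | 15 min |

| run | time / min | target / % | side product / % |
|---|---|---|---|
| beta | 0.833 | 0 | 0 |
| beta | 2.50 | 2.6 | 0.8 |
| beta | 4.00 | 6.4 | 0.8 |
| beta | 6.00 | 11.8 | 2.5 |
| beta | 10.0 | 22.2 | 6.9 |
| alpha | 1.33 | 0.9 | 0.7 |
| alpha | 2.50 | 2.7 | 0.4 |
| alpha | 4.00 | 8.0 | 1.2 |
| alpha | 8.00 | 19.3 | 3.1 |
| alpha | 15.0 | 35.5 | 7.7 |
| theta | 1.33 | 0.9 | 0.8 |
| theta | 4.00 | 6.1 | 2.7 |
| theta | 8.00 | 15.5 | 6.8 |
| theta | 10.0 | 19.4 | 7.6 |
| theta | 15.0 | 24.7 | 15.1 |

(standard deviation of a reading: 0.5 percentage points)

- order of the set-ups by the share of target in all that became target or side product, at the outlet or at the end, highest first (north-west / east / south-east / south-west)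
- share of target in all that became target or side product, at the outlet or at the end, north-west
- share of target in all that became target or side product, at the outlet or at the end, east
- share of target in all that became target or side product, at the outlet or at the end, south-east
- share of target in all that became target or side product, at the outlet or at the end, south-west

- a species is counted by the substrate in it: one side product counts as two
- the stated concentrations are those of everything mixed, before any reaction; amounts are the same in each set-up
- the feed brings no volume worth counting
- the earlier runs were made in a closed, stirred flask

The later readings of the earlier runs show a drift. In the theta run, side product per target climbs from 0.439 at 8.00 min to 0.611 at 15.0 min, while the alpha run, charged with less substrate, stands at 0.217 at 15.0 min. A side product that counts as two substrates and grows with both target and substrate reads, to me, as one target taking up one more substrate. That is my assumption, and it makes target a station on the road, not the end of it.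

Now look at the charge. Partner is the limiting reagent, since its charge is smaller than that of substrate. Suppose each partner makes one target, and each unit of substrate beyond that takes one target away:

excess substrate = 0.0150 M

target at the end = 0.0200 M

E = 40.0%

E is the end share: the share of target in target plus side product, reckoned for substrate at zero and every partner turned into target. On this supposition, a share at 15 min with this charge is a stop on the way down to E. So I expect east, where target appears late, to stand above north-west.

The forecast orders the set-ups south-west > north-west > south-east > east, with north-west 77.5%, east 67%, south-east 77% and south-west 81.5%. Its ground is that target gains as the ratio of substrate to partner falls: “Feeding substrate keeps it low, which is best”. We part on east, which it places last.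

The flask gives east > north-west > south-west > south-east: north-west 72.7%, east 78.4%, south-east 40.6%, south-west 65.7%, so east stands above north-west.

    substrate ⇌ open intermediate (K = 12.0, k = 0.0120 s⁻¹)
    partner → second intermediate (k = 0.00500 s⁻¹)
    open intermediate + second intermediate → target (k = 0.0320 M⁻¹ s⁻¹)
    substrate + target → side product (k = 0.140 M⁻¹ s⁻¹)

By the step from substrate + target alone, with concentrations as charged, target in north-west has a half-life of 1.7 min, shorter than the 15 min of the run. Yet north-west ends at 72.7%, above the end share of 40.0%, with 4.03% of its charge still standing as substrate. Left for 150 min, ten times as long, east comes down from 78.4% to 37.8%, lower than the end share of 40.0%.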